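The route rests on cutting the bond between C2 of the tetrahydrofuran (ring A: O1, C2, C3, C4, C5) and the trimethoxyphenyl ring. The C3 hydroxymethyl group and the C4 acyl carbon are cis, so they can be tied as a γ-lactone (temporary ring B). The precursor of the key step is therefore a cup-shaped, aryl-free bicyclic lactone. A trityl cation abstracts hydride from the ether CH2 remote from the lactone carbonyl, and an aryltrifluoroborate adds to the convex face of the oxocarbenium ion. One operation turns a C–H bond into the C2–aryl bond and sets C2. An aryllithium finally opens ring B to ketone and alcohol.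

Key step: step 4

Remark on numbering: target atoms are O1, C2 (aryl), C3 (CH2OH), C4 (aroyl), C5. The bicyclic compounds carry furo[3,4-c]furan numbers, in which C4, C3a, C6a, C6, C1 and C3 become C2, C3, C4, C5, the ketone carbon and the CH2OH carbon of the target.

Assumption: 12 is written as the open hydroxy ketone, the form into which its bicyclic hemiketal tautomer equilibrates after work-up.

Step 1
Reactants: 1 furan-3,4-diyldimethanol
Product: 2 [(3R,4S)-tetrahydrofuran-3,4-diyl]dimethanol (cis, meso)
Conditions: H2 (60 bar), Rh/Al2O3 (5 wt % Rh), MeOH, 40 °C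
Reagents that add atoms: none
Why: Heterogeneous catalytic hydrogenation of a furan delivers all hydrogen from the catalyst surface to one face of the flat ring, so the two CH2OH groups end up cis (meso), and rhodium is chosen over palladium to suppress C–O hydrogenolysis.

Step 2
Reactants: 2 [(3R,4S)-tetrahydrofuran-3,4-diyl]dimethanol
Product: 4 (3aS,6aR)-tetrahydro-1H,3H-furo[3,4-c]furan-1-one, via bicyclic lactol 3 (not isolated)
Conditions: horse liver alcohol dehydrogenase, NAD+ (cat.), water-forming NADH oxidase, air, phosphate buffer pH 8, 25 °C
Reagents that add atoms: none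
Why: In this enzymatic oxidative desymmetrisation of a meso 1,4-diol, the NAD+-dependent alcohol dehydrogenase should oxidise only the hydroxymethyl group on the (S)-configured ring carbon, as it does with cis-1,2-bis(hydroxymethyl)cycloalkanes; the hydroxy aldehyde closes to lactol 3 and is oxidised again, which fixes C6a as R and C3a as S (C4 and C3 of the target).

Step 3
Reactants: 5 (3,4,5-trimethoxyphenyl)boronic acid
Product: 6 potassium trifluoro(3,4,5-trimethoxyphenyl)borate
Conditions: KHF2 (aq), MeOH, rt
Reagents that add atoms: potassium hydrogen difluoride, [K+].[F-].F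
Why: This is the standard fluoride exchange that turns an arylboronic acid into its air-stable potassium trifluoroborate, and no stereocentre is involved.

Step 4
Reactants: 4 (3aS,6aR)-tetrahydro-1H,3H-furo[3,4-c]furan-1-one, 6 potassium trifluoro(3,4,5-trimethoxyphenyl)borate
Product: 8 (3aR,4S,6aR)-4-(3,4,5-trimethoxyphenyl)tetrahydro-1H,3H-furo[3,4-c]furan-1-one, via oxocarbenium tetrafluoroborate 7 (not isolated)
Conditions: Ph3CBF4 (0.95 equiv), ClCH2CH2Cl, 40 °C; then 6, MeCN, −30 °C to rt
Reagents that add atoms: none
Why: Ph3C+ takes a hydride from an ether C–H bond of 4 to give the bicyclic oxocarbenium ion 7, and the aryl group of 6 then passes from boron to the cationic carbon with loss of BF3. The closest known reaction types are the trityl-cation-mediated oxidative C–H functionalisation of cyclic ethers and the addition of potassium organotrifluoroborates to oxocarbenium ions; no ring is closed, rings A and B are carried through intact. The step needs site selectivity among three OCH2 groups: C3 is an acyloxy carbon and inert, C6 sits next to C6a, which bears the lactone carbonyl directly and so destabilises a cation at C6, and this leaves C4 as the most hydridic position. The new stereocentre C4 (S) is controlled by the cup shape of the cis-fused bicycle, since 6 can reach the cation only from the convex face, which puts the aryl group exo and trans to the C3a–C3 bond; the BF3 set free can equilibrate the benzylic ether only towards this same, more stable isomer. Attack through the carbon–boron bond fixes the 3,4,5-trimethoxy pattern, which a Friedel–Crafts reaction of 1,2,3-trimethoxybenzene would not give. Reversible proton loss from C3a of 7 cannot scramble that centre, because only the cis-fused ring system can re-form, and a slight deficit of Ph3CBF4 keeps the more hydridic product 8 from being oxidised.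

Step 5
Reactants: 8 (3aR,4S,6aR)-4-(3,4,5-trimethoxyphenyl)tetrahydro-1H,3H-furo[3,4-c]furan-1-one, 9 4-bromo-1,2-dimethoxybenzene
Product: 12 magnone B, (2S,3R,4R)-4-(3,4-dimethoxybenzoyl)-3-(hydroxymethyl)-2-(3,4,5-trimethoxyphenyl)tetrahydrofuran, via 3,4-dimethoxyphenyllithium 10 (not isolated), via lithium hemiketal alkoxide 11 (not isolated)
Conditions: 9, n-BuLi, THF, −78 °C; added to 8, THF, −78 °C; AcOH quench at −78 °C
Reagents that add atoms: none
Why: Bromine–lithium exchange gives 10, whose 1,2-addition to the γ-lactone stops at the lithium hemiketal alkoxide 11 that is stable at −78 °C, so the cold acidic quench releases ketone and primary alcohol together; no stereocentre is formed, and C4 keeps the cis relation imposed by ring B because no base is left when the ketone appears.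

Compound list
1 | furan-3,4-diyldimethanol | OCc1cocc1CO | starting material
2 | [(3R,4S)-tetrahydrofuran-3,4-diyl]dimethanol (cis, meso) | OC[C@H]1COC[C@H]1CO | intermediate
3 | (3aS,6aR)-tetrahydro-1H,3H-furo[3,4-c]furan-1-ol (lactol, both anomers) | OC1[C@H]2COC[C@H]2CO1 | intermediate
4 | (3aS,6aR)-tetrahydro-1H,3H-furo[3,4-c]furan-1-one | O=C1[C@H]2COC[C@H]2CO1 | intermediate
5 | (3,4,5-trimethoxyphenyl)boronic acid | COc1cc(B(O)O)cc(OC)c1OC | starting material
6 | potassium trifluoro(3,4,5-trimethoxyphenyl)borate | [K+].COc1cc([B-](F)(F)F)cc(OC)c1OC | intermediate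
7 | bicyclic oxocarbenium tetrafluoroborate (cation at C4 of 4) | O=C1[C@H]2C[O+]=C[C@H]2CO1.F[B-](F)(F)F | intermediate
8 | (3aR,4S,6aR)-4-(3,4,5-trimethoxyphenyl)tetrahydro-1H,3H-furo[3,4-c]furan-1-one | O=C1[C@H]2CO[C@H](c3cc(OC)c(OC)c(OC)c3)[C@H]2CO1 | intermediate
9 | 4-bromo-1,2-dimethoxybenzene | COc1ccc(Br)cc1OC | starting material
10 | (3,4-dimethoxyphenyl)lithium | [Li]c1ccc(OC)c(OC)c1 | intermediate
11 | lithium alkoxide of the bicyclic hemiketal (aryl and OLi on C1 of 8) | [Li]OC1(c2ccc(OC)c(OC)c2)[C@H]2CO[C@H](c3cc(OC)c(OC)c(OC)c3)[C@H]2CO1 | intermediate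
12 | magnone B, (2S,3R,4R)-4-(3,4-dimethoxybenzoyl)-3-(hydroxymethyl)-2-(3,4,5-trimethoxyphenyl)tetrahydrofuran | COc1ccc(C(=O)[C@H]2CO[C@H](c3cc(OC)c(OC)c(OC)c3)[C@H]2CO)cc1OC | target

Total step count: 5. Longest linear sequence: 4 steps (1 → 2 → 4 → 8 → 12).

Steps most likely to fail

**Step 4 (key step).**
- What may go wrong: hydride abstraction from an ether that the lactone deactivates may be too slow or may lose its site preference. The cation may also condense with its own enol ether, and the benzylic ether product may be oxidised further.
- Fallback: the oxidation level of C4 is raised first, and the cation is then made by ionisation of a leaving group.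
  - Setting out from 4, RuCl3 (cat.)/NaIO4 in EtOAc/MeCN/H2O oxidises the same ether CH2 to the C2-symmetric (3aR,6aR)-tetrahydrofuro[3,4-c]furan-1,4-dione F1.
  - The two carbonyl groups of F1 are homotopic, so one equivalent of i-Bu2AlH at −78 °C can give only one lactol, (3aR,6aR)-4-hydroxytetrahydro-1H,3H-furo[3,4-c]furan-1-one F2.
  - Ac2O/pyridine converts it into (3aR,6aR)-1-oxotetrahydro-1H,3H-furo[3,4-c]furan-4-yl acetate F3.
  - BF3·OEt2 with 6 in MeCN/CH2Cl2 at −30 °C brings the sequence back to 8 by the same convex-face addition.

**Step 5.**
- What may go wrong: the tetrahedral intermediate may collapse early and take up a second aryl group. The lactone may be enolised, with β-elimination of the ring A oxygen, and C4 may epimerise if the mixture warms before the quench.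
- Fallback: the acyl transfer is split into two controlled events.
  - Setting out from 8, MeNH(OMe)·HCl/i-PrMgCl in THF opens ring B to (3R,4R,5S)-4-(hydroxymethyl)-N-methoxy-N-methyl-5-(3,4,5-trimethoxyphenyl)tetrahydrofuran-3-carboxamide F4.
  - Two equivalents of 10 (the first is consumed by the hydroxyl group) give a chelated adduct that cannot add a second aryl group. It collapses to 12 only on cold acidic quench.

**Step 2.**
- What may go wrong: the enzyme may accept the polar oxa-diol poorly, may discriminate the enantiotopic hydroxymethyl groups incompletely, or the lactone may hydrolyse in the buffer.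
- Fallback: acyl-transfer desymmetrisation followed by chemical oxidation.
  - Setting out from 2, a lipase (triacylglycerol hydrolase class, chosen by screening) with vinyl acetate acetylates one enantiotopic group to [(3S,4S)-4-(hydroxymethyl)tetrahydrofuran-3-yl]methyl acetate F5.
  - TEMPO/PhI(OAc)2 in wet MeCN oxidises the free CH2OH to (3R,4S)-4-(acetoxymethyl)tetrahydrofuran-3-carboxylic acid F6.
  - K2CO3/MeOH frees (3R,4R)-4-(hydroxymethyl)tetrahydrofuran-3-carboxylic acid F7, which closes to 4 on acidification.

Further compounds
F1 | step 4 | (3aR,6aR)-tetrahydrofuro[3,4-c]furan-1,4-dione | O=C1[C@H]2COC(=O)[C@H]2CO1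
F2 | step 4 | (3aR,6aR)-4-hydroxytetrahydro-1H,3H-furo[3,4-c]furan-1-one (both anomers) | O=C1[C@H]2COC(O)[C@H]2CO1
F3 | step 4 | (3aR,6aR)-1-oxotetrahydro-1H,3H-furo[3,4-c]furan-4-yl acetate (both anomers) | O=C1[C@H]2COC(OC(C)=O)[C@H]2CO1
F4 | step 5 | (3R,4R,5S)-4-(hydroxymethyl)-N-methoxy-N-methyl-5-(3,4,5-trimethoxyphenyl)tetrahydrofuran-3-carboxamide | CON(C)C(=O)[C@H]1CO[C@H](c2cc(OC)c(OC)c(OC)c2)[C@H]1CO
F5 | step 2 | [(3S,4S)-4-(hydroxymethyl)tetrahydrofuran-3-yl]methyl acetate | OC[C@H]1COC[C@H]1COC(C)=O
F6 | step 2 | (3R,4S)-4-(acetoxymethyl)tetrahydrofuran-3-carboxylic acid | OC(=O)[C@H]1COC[C@H]1COC(C)=O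
F7 | step 2 | (3R,4R)-4-(hydroxymethyl)tetrahydrofuran-3-carboxylic acid | OC(=O)[C@H]1COC[C@H]1CO
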